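**Strategy**

The route rests on cutting the bond between the exocyclic CH2 and the quaternary oxirane carbon C1 of the 7-oxabicyclo[4.1.0]heptene. Without its oxirane oxygen, C1 is the sp2 terminus of a cyclohexa-1,3-diene, so this bond is made by Migita–Kosugi–Stille hydroxymethylation of a dienyl triflate, which completes the carbon skeleton in one operation. The precursor is a (5R,6R)-5-silyloxy-6-hydroxycyclohexadienyl triflate whose cis-diol carbons are C2 and C3 of D-ribose (zinc fragmentation–allylation, ring-closing metathesis, oxidation, enol triflation). The key step exploits the C1=C6 alkene latent in the oxirane: once coupled, the allylic C2 hydroxyl steers the epoxidation to its own face, and a single dibenzoylation installs both esters.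

Key step: step 8

Remark: the SMILES is read as the all-cis isomer (oxirane oxygen, C2 benzoate and C3 hydroxyl on one ring face, CH2OBz on the other), i.e. (1S,2R,3R,6S); its C2/C3 cis-diol has the configuration of C2/C3 of D-ribose.

**Route**

Step 1
Reactants: 1 methyl 2,3-O-isopropylidene-β-D-ribofuranoside
Product: 2 methyl 5-deoxy-5-iodo-2,3-O-isopropylidene-β-D-ribofuranoside
Conditions: I2, PPh3, imidazole, toluene, 70 °C
Reagents that add atoms: iodine, II
Why: Garegg–Samuelsson (Appel-type) iodination, in which the primary 5-OH is activated as an alkoxyphosphonium ion and displaced by iodide (SN2) without touching any stereocentre.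

Step 2
Reactants: 2 methyl 5-deoxy-5-iodo-2,3-O-isopropylidene-β-D-ribofuranoside
Product: 4 1-[(4S,5R)-5-ethenyl-2,2-dimethyl-1,3-dioxolan-4-yl]but-3-en-1-ol (both carbinol epimers), via pentenal 3 (not isolated)
Conditions: Zn dust (activated), THF–H2O (4:1), ultrasound, 40 °C
Reagents that add atoms: allyl bromide, C=CCBr
Why: Bernet–Vasella reductive fragmentation (zinc insertion into C–I, expulsion of the ring oxygen and collapse of the methyl acetal) should unmask aldehyde 3, which is trapped at once by allylzinc bromide in a Barbier allylation; the new carbinol centre forms unselectively and is erased in step 4, while the two ribose-derived centres are untouched.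

Step 3
Reactants: 4 1-[(4S,5R)-5-ethenyl-2,2-dimethyl-1,3-dioxolan-4-yl]but-3-en-1-ol
Product: 5 (3aS,7aR)-2,2-dimethyl-3a,4,5,7a-tetrahydro-1,3-benzodioxol-4-ol (cis-fused, both C4 epimers)
Conditions: Grubbs second-generation catalyst (2 mol %), CH2Cl2, 40 °C
Reagents that add atoms: none
Why: Ring-closing metathesis of the 1,7-diene should close the cyclohexene with loss of ethylene, the ruthenium carbene tolerating the free hydroxyl and the acetonide.

Step 4
Reactants: 5 (3aS,7aR)-2,2-dimethyl-3a,4,5,7a-tetrahydro-1,3-benzodioxol-4-ol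
Product: 6 (3aR,7aR)-2,2-dimethyl-3a,7a-dihydro-1,3-benzodioxol-4(5H)-one
Conditions: Dess–Martin periodinane, pyridine, CH2Cl2, 0 °C to rt
Reagents that add atoms: none
Why: Dess–Martin oxidation converts both carbinol epimers into one ketone under near-neutral conditions that should leave the β,γ-alkene unconjugated and the α-alkoxy centre intact.

Step 5
Reactants: 6 (3aR,7aR)-2,2-dimethyl-3a,7a-dihydro-1,3-benzodioxol-4(5H)-one
Product: 8 (3aR,7aR)-2,2-dimethyl-3a,7a-dihydro-1,3-benzodioxol-4-yl trifluoromethanesulfonate, via potassium dienolate 7 (not isolated)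
Conditions: KHMDS, THF, −78 °C; then PhNTf2, −78 to −20 °C
Reagents that add atoms: N-phenylbis(trifluoromethanesulfonimide), O=S(=O)(N(c1ccccc1)S(=O)(=O)C(F)(F)F)C(F)(F)F
Why: Kinetic deprotonation at C5, the CH2 that is both α to the carbonyl and allylic, should give the linear dienolate, whose O-sulfonylation (enol triflate formation) at low temperature outruns loss of the allylic alkoxide.

Step 6
Reactants: 8 (3aR,7aR)-2,2-dimethyl-3a,7a-dihydro-1,3-benzodioxol-4-yl trifluoromethanesulfonate
Product: 9 (5R,6R)-5,6-dihydroxycyclohexa-1,3-dien-1-yl trifluoromethanesulfonate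
Conditions: TFA–H2O–THF (1:1:4), 0 °C
Reagents that add atoms: none
Why: Acid-catalysed acetal hydrolysis frees the cis-diol, and the electron-withdrawing triflate on the diene should retard ionisation and dehydration to a phenol, as halogens do in 3-halo arene cis-dihydrodiols.

Step 7
Reactants: 9 (5R,6R)-5,6-dihydroxycyclohexa-1,3-dien-1-yl trifluoromethanesulfonate
Product: 10 (5R,6R)-5-[(tert-butyldimethylsilyl)oxy]-6-hydroxycyclohexa-1,3-dien-1-yl trifluoromethanesulfonate
Conditions: TBSCl (1.1 equiv), imidazole, DMF, −20 to 0 °C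
Reagents that add atoms: tert-butyldimethylsilyl chloride, CC(C)(C)[Si](C)(C)Cl
Why: Silyl ether formation should occur selectively at the less hindered distal hydroxyl (C5), because the C6 hydroxyl is shielded by the adjacent triflate-bearing carbon, the selectivity pattern known for 3-halo cis-dihydrodiols.

Step 8
Reactants: 10 (5R,6R)-5-[(tert-butyldimethylsilyl)oxy]-6-hydroxycyclohexa-1,3-dien-1-yl trifluoromethanesulfonate, 11 (tributylstannyl)methanol
Product: 12 (1S,6R)-6-[(tert-butyldimethylsilyl)oxy]-2-(hydroxymethyl)cyclohexa-2,4-dien-1-ol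
Conditions: Pd2(dba)3 (2.5 mol %), AsPh3 (20 mol %), LiCl (3 equiv), NMP, 50 °C
Reagents that add atoms: none
Why: Pd(0) inserts into the C1–OTf bond of the dienyl triflate (chloride from LiCl stabilises the alkenyl–Pd(II) species), the hydroxymethyl group is transferred from tin to palladium in preference to butyl because its α-oxygen accelerates transmetalation, and reductive elimination forms the C(sp2)–CH2OH bond with the diene intact. This is a Migita–Kosugi–Stille coupling, the known hydroxymethylation of aryl halides and enol triflates with (tributylstannyl)methanol. No ring is closed and no stereocentre is formed, since the coupled carbon stays trigonal and becomes the quaternary oxirane carbon only in step 9. The step needs chemoselectivity for C–C coupling over loss of the allylic oxygen groups (aromatisation) and tolerance of the free ring hydroxyl; the neutral, mild conditions, the silyl ether on the distal oxygen and the inertness of the tin reagent towards hydroxyl groups should secure this.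

Step 9
Reactants: 12 (1S,6R)-6-[(tert-butyldimethylsilyl)oxy]-2-(hydroxymethyl)cyclohexa-2,4-dien-1-ol
Product: 13 (1R,2R,3R,6S)-3-[(tert-butyldimethylsilyl)oxy]-1-(hydroxymethyl)-7-oxabicyclo[4.1.0]hept-4-en-2-ol
Conditions: VO(acac)2 (5 mol %), t-BuOOH (1.2 equiv, decane), CH2Cl2, 0 °C
Reagents that add atoms: tert-butyl hydroperoxide, CC(C)(C)OO
Why: In this vanadium-catalysed hydroxyl-directed epoxidation the vanadate ester of the ring allylic hydroxyl (chelated by the primary one) should deliver oxygen to the trisubstituted alkene from the face of that hydroxyl, setting both oxirane centres cis to the two ring oxygens, while the other alkene is only homoallylic and reacts more slowly.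

Step 10
Reactants: 13 (1R,2R,3R,6S)-3-[(tert-butyldimethylsilyl)oxy]-1-(hydroxymethyl)-7-oxabicyclo[4.1.0]hept-4-en-2-ol
Product: 14 [(1S,2R,3R,6S)-2-(benzoyloxy)-3-[(tert-butyldimethylsilyl)oxy]-7-oxabicyclo[4.1.0]hept-4-en-1-yl]methyl benzoate
Conditions: Bz2O (3 equiv), Et3N, DMAP (cat.), CH2Cl2, 0 °C to rt
Reagents that add atoms: benzoic anhydride, O=C(OC(=O)c1ccccc1)c1ccccc1
Why: DMAP-catalysed acylation should benzoylate the primary and the secondary hydroxyl in one operation under chloride-free, non-acidic conditions that spare the vinyl oxirane.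

Step 11
Reactants: 14 [(1S,2R,3R,6S)-2-(benzoyloxy)-3-[(tert-butyldimethylsilyl)oxy]-7-oxabicyclo[4.1.0]hept-4-en-1-yl]methyl benzoate
Product: 15 [(1S,2R,3R,6S)-2-(benzoyloxy)-3-hydroxy-7-oxabicyclo[4.1.0]hept-4-en-1-yl]methyl benzoate
Conditions: HF·pyridine, pyridine, THF, 0 °C to rt
Reagents that add atoms: none
Why: Fluoride-mediated desilylation under buffered, weakly acidic conditions should free the C3 hydroxyl without opening the oxirane or triggering benzoyl migration from C2 to C3.

**Compound list**

1 | methyl 2,3-O-isopropylidene-β-D-ribofuranoside | CO[C@@H]1O[C@H](CO)[C@H]2OC(C)(C)O[C@@H]12 | starting material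
2 | methyl 5-deoxy-5-iodo-2,3-O-isopropylidene-β-D-ribofuranoside | CO[C@@H]1O[C@H](CI)[C@H]2OC(C)(C)O[C@@H]12 | intermediate
3 | 4,5-dideoxy-2,3-O-isopropylidene-D-erythro-pent-4-enose, (4R,5R)-5-ethenyl-2,2-dimethyl-1,3-dioxolane-4-carbaldehyde | O=C[C@@H]1OC(C)(C)O[C@@H]1C=C | intermediate (not isolated)
4 | 1-[(4S,5R)-5-ethenyl-2,2-dimethyl-1,3-dioxolan-4-yl]but-3-en-1-ol (both carbinol epimers) | C=CCC(O)[C@@H]1OC(C)(C)O[C@@H]1C=C | intermediate
5 | (3aS,7aR)-2,2-dimethyl-3a,4,5,7a-tetrahydro-1,3-benzodioxol-4-ol (both C4 epimers) | OC1CC=C[C@H]2OC(C)(C)O[C@@H]12 | intermediate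
6 | (3aR,7aR)-2,2-dimethyl-3a,7a-dihydro-1,3-benzodioxol-4(5H)-one | O=C1CC=C[C@H]2OC(C)(C)O[C@@H]12 | intermediate
7 | potassium (3aR,7aR)-2,2-dimethyl-3a,7a-dihydro-1,3-benzodioxol-4-olate | [K+].[O-]C1=CC=C[C@H]2OC(C)(C)O[C@@H]12 | intermediate (not isolated)
8 | (3aR,7aR)-2,2-dimethyl-3a,7a-dihydro-1,3-benzodioxol-4-yl trifluoromethanesulfonate | O=S(=O)(OC1=CC=C[C@H]2OC(C)(C)O[C@@H]12)C(F)(F)F | intermediate
9 | (5R,6R)-5,6-dihydroxycyclohexa-1,3-dien-1-yl trifluoromethanesulfonate | O=S(=O)(OC1=CC=C[C@@H](O)[C@H]1O)C(F)(F)F | intermediate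
10 | (5R,6R)-5-[(tert-butyldimethylsilyl)oxy]-6-hydroxycyclohexa-1,3-dien-1-yl trifluoromethanesulfonate | O=S(=O)(OC1=CC=C[C@@H](O[Si](C)(C)C(C)(C)C)[C@H]1O)C(F)(F)F | intermediate
11 | (tributylstannyl)methanol | OC[Sn](CCCC)(CCCC)CCCC | starting material
12 | (1S,6R)-6-[(tert-butyldimethylsilyl)oxy]-2-(hydroxymethyl)cyclohexa-2,4-dien-1-ol | OCC1=CC=C[C@@H](O[Si](C)(C)C(C)(C)C)[C@H]1O | intermediate
13 | (1R,2R,3R,6S)-3-[(tert-butyldimethylsilyl)oxy]-1-(hydroxymethyl)-7-oxabicyclo[4.1.0]hept-4-en-2-ol | OC[C@]12O[C@H]1C=C[C@@H](O[Si](C)(C)C(C)(C)C)[C@H]2O | intermediate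
14 | [(1S,2R,3R,6S)-2-(benzoyloxy)-3-[(tert-butyldimethylsilyl)oxy]-7-oxabicyclo[4.1.0]hept-4-en-1-yl]methyl benzoate | O=C(OC[C@]12O[C@H]1C=C[C@@H](O[Si](C)(C)C(C)(C)C)[C@H]2OC(=O)c1ccccc1)c1ccccc1 | intermediate
15 | [(1S,2R,3R,6S)-2-(benzoyloxy)-3-hydroxy-7-oxabicyclo[4.1.0]hept-4-en-1-yl]methyl benzoate | O=C(OC[C@]12O[C@H]1C=C[C@@H](O)[C@H]2OC(=O)c1ccccc1)c1ccccc1 | target

**Summary**

Total step count: 11. Longest linear sequence: 11 steps (1 to 15).

Steps most likely to fail:

Step 5. The dienolate may expel the allylic alkoxide of the acetonide (vinylogous β-elimination) and aromatise, or deprotonation may occur at the alkoxy-bearing α-carbon. The fallback avoids any enolate; it sets out from ketone 6 and returns at 12. Hydrazine hydrate in ethanol should give the hydrazone of ketone 6 F1, and Barton iodination (I2, tetramethylguanidine, THF, 0 °C) should convert it into (3aR,7aR)-4-iodo-2,2-dimethyl-3a,7a-dihydro-1,3-benzodioxole F2. Aqueous acid should then free (1R,2R)-3-iodocyclohexa-3,5-diene-1,2-diol F3, and silylation of the distal hydroxyl (TBSCl, imidazole) should give (1R,6R)-6-[(tert-butyldimethylsilyl)oxy]-2-iodocyclohexa-2,4-dien-1-ol F4. Stille coupling of this iodide with 11 should then give 12.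

Step 8. Transfer of the sp3 hydroxymethyl group from tin may be slow, so that thermal dehydration to an arene or Diels–Alder dimerisation of the diene competes. The fallback sets out from triflate 10 and returns at 12. Palladium-catalysed methoxycarbonylation (CO 1 atm, Pd(OAc)2, PPh3, Et3N, MeOH–DMF, rt) should form the same C–C bond by CO insertion and give methyl (5R,6S)-5-[(tert-butyldimethylsilyl)oxy]-6-hydroxycyclohexa-1,3-diene-1-carboxylate F5. Reduction with DIBAL-H (CH2Cl2, −78 °C) should then give 12.

Step 9. Oxygen delivery through the primary vanadate alone may erode facial selectivity, or the second alkene may be attacked. The fallback sets out from 12 and returns at 14. Selective benzoylation of the primary hydroxyl (BzCl, 2,4,6-collidine, CH2Cl2, −78 °C) should give [(5R,6S)-5-[(tert-butyldimethylsilyl)oxy]-6-hydroxycyclohexa-1,3-dien-1-yl]methyl benzoate F6. Vanadium-catalysed epoxidation, now directed only by the ring hydroxyl, should give [(1R,2R,3R,6S)-3-[(tert-butyldimethylsilyl)oxy]-2-hydroxy-7-oxabicyclo[4.1.0]hept-4-en-1-yl]methyl benzoate F7. Benzoylation (Bz2O, Et3N, DMAP) should then give 14.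

**Further compounds**

F1 | step 5 | hydrazone of (3aR,7aR)-2,2-dimethyl-3a,7a-dihydro-1,3-benzodioxol-4(5H)-one | NN=C1CC=C[C@H]2OC(C)(C)O[C@@H]12
F2 | step 5 | (3aR,7aR)-4-iodo-2,2-dimethyl-3a,7a-dihydro-1,3-benzodioxole | IC1=CC=C[C@H]2OC(C)(C)O[C@@H]12
F3 | step 5 | (1R,2R)-3-iodocyclohexa-3,5-diene-1,2-diol | IC1=CC=C[C@@H](O)[C@H]1O
F4 | step 5 | (1R,6R)-6-[(tert-butyldimethylsilyl)oxy]-2-iodocyclohexa-2,4-dien-1-ol | IC1=CC=C[C@@H](O[Si](C)(C)C(C)(C)C)[C@H]1O
F5 | step 8 | methyl (5R,6S)-5-[(tert-butyldimethylsilyl)oxy]-6-hydroxycyclohexa-1,3-diene-1-carboxylate | COC(=O)C1=CC=C[C@@H](O[Si](C)(C)C(C)(C)C)[C@H]1O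
F6 | step 9 | [(5R,6S)-5-[(tert-butyldimethylsilyl)oxy]-6-hydroxycyclohexa-1,3-dien-1-yl]methyl benzoate | O=C(OCC1=CC=C[C@@H](O[Si](C)(C)C(C)(C)C)[C@H]1O)c1ccccc1
F7 | step 9 | [(1R,2R,3R,6S)-3-[(tert-butyldimethylsilyl)oxy]-2-hydroxy-7-oxabicyclo[4.1.0]hept-4-en-1-yl]methyl benzoate | O=C(OC[C@]12O[C@H]1C=C[C@@H](O[Si](C)(C)C(C)(C)C)[C@H]2O)c1ccccc1
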